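A direct plan would condense 4-O-benzylresacetophenone A1 with 2,4,5-trimethoxybenzaldehyde A2 to the 2′-hydroxychalcone A3, and turn A3 into the 7-benzyloxyisoflavone A4 by oxidative 1,2-aryl migration and acid ring closure. After debenzylation it would bring in the prenyl group through the 7-O-(1,1-dimethylallyl) ether A5, aromatic Claisen rearrangement and O-methylation. Its weakest steps would be:
- the oxidative aryl migration, which would need a stoichiometric trivalent thallium oxidant on a substrate whose ring B is very easily over-oxidised;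
- the Claisen rearrangement near 180 °C, which would have to choose C8 over C6 and avoid chroman formation;
- the benzyl protection, deprotection and alkyne-to-alkene adjustment around it, which would add about four steps without adding complexity.

The route would grow ring A from cyclohexane-1,3-dione instead of buying it as an arene. In the target, C8 lies between the oxygen-bearing carbons C7 and C8a, just as C2 of a 1,3-dione lies between its carbonyls; the prenyl group would therefore enter by simple enolate C-alkylation, and the methyl enol ether that masks the dione is the future 7-OMe. The key step joins the halves at C4–C4a by C-acylation of the kinetic α′-enolate of this vinylogous ester with a (2,4,5-trimethoxyphenyl)acetyl donor, fixing the whole ring A pattern at once. Ring C is then closed on the dihydro ring and ring A is aromatized last, so no aryl migration, phenol protection or Claisen rearrangement remains.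

Key step: step 4

Assumption: (2,4,5-trimethoxyphenyl)acetic acid is taken as a purchasable starting material. Diketone 8 and enaminone 9 are drawn as keto tautomers, although they should exist largely as chelated enols; this does not change the chemistry.

Step 1
Reactants: 1 cyclohexane-1,3-dione; 2 1-bromo-3-methylbut-2-ene (prenyl bromide)
Product: 3 2-(3-methylbut-2-en-1-yl)cyclohexane-1,3-dione
Conditions: KOH (1.0 equiv), H2O, 0 °C → rt, 16 h; then 1 M HCl to pH 3
Reagents that add atoms: none
Why: Enolate C-alkylation (SN2) of the doubly activated C2 by the soft allylic bromide; water solvates the enolate oxygens and should favour C- over O-alkylation, and no stereocentre is formed.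

Step 2
Reactants: 3 2-(3-methylbut-2-en-1-yl)cyclohexane-1,3-dione
Product: 4 3-methoxy-2-(3-methylbut-2-en-1-yl)cyclohex-2-en-1-one
Conditions: Me2SO4 (1.2 equiv), K2CO3 (1.5 equiv), acetone, reflux, 6 h
Reagents that add atoms: dimethyl sulfate (COS(=O)(=O)OC)
Why: Williamson-type O-alkylation of the enolised, symmetric 2-substituted dione by the hard electrophile should give a single vinylogous ester whose methoxy group is the future 7-OMe; the basic medium leaves the acid-sensitive prenyl alkene untouched.

Step 3
Reactants: 5 (2,4,5-trimethoxyphenyl)acetic acid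
Product: 6 1-(1H-benzotriazol-1-yl)-2-(2,4,5-trimethoxyphenyl)ethan-1-one
Conditions: 1H-benzotriazole (4 equiv), SOCl2 (1.1 equiv), CH2Cl2, rt, 3 h
Reagents that add atoms: 1H-benzotriazole (c1ccc2[nH]nnc2c1)
Why: Acid activation by SOCl2 followed by N-acylation of benzotriazole (acyl substitution) should give a crystalline, storable acyl donor that C-acylates enolates; the excess benzotriazole binds the HCl.

Step 4
Reactants: 4 3-methoxy-2-(3-methylbut-2-en-1-yl)cyclohex-2-en-1-one; 6 1-(1H-benzotriazol-1-yl)-2-(2,4,5-trimethoxyphenyl)ethan-1-one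
Product: 8 3-methoxy-2-(3-methylbut-2-en-1-yl)-6-[(2,4,5-trimethoxyphenyl)acetyl]cyclohex-2-en-1-one, via lithium dienolate 7 (not isolated)
Conditions: 4 (2.1 equiv), LiN(i-Pr)2 (2.1 equiv), THF, −78 °C, 45 min; then 6 (1.0 equiv), −78 → −20 °C, 2 h; sat. aq. NH4Cl
Reagents that add atoms: none
Why: LiN(i-Pr)2 removes the kinetically most accessible proton of vinylogous ester 4, the α′-H at C6 (the future C4a), to give the cross-conjugated dienolate 7, whose carbon terminus adds to the acyl carbon of 6; collapse of the tetrahedral intermediate with loss of benzotriazolide forms the C4–C4a bond. The closest known reaction types are the Stork–Danheiser α′-functionalisation of 3-alkoxycyclohexenone enolates and the Claisen-type C-acylation of ketone lithium enolates with N-acylbenzotriazoles. No ring is closed; the step joins the ring A precursor to the ring B fragment and fixes the whole 1,2,3,4-pattern of ring A (O at C8a, prenyl at C8, OMe at C7, acyl at C4a) without any aromatic substitution. The new centre at C6 is formed racemic, is enolised in the β-diketone and becomes sp2 in step 5, so it needs no control. The step needs α′- over γ-regioselectivity, secured by irreversible deprotonation at −78 °C, and C- over O-acylation, secured by the lithium counter-ion and the soft benzotriazolide leaving group; the second equivalent of 7 deprotonates 8 as it forms, which should prevent double acylation and returns one equivalent of 4.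

Step 5
Reactants: 8 3-methoxy-2-(3-methylbut-2-en-1-yl)-6-[(2,4,5-trimethoxyphenyl)acetyl]cyclohex-2-en-1-one
Product: 10 7-methoxy-8-(3-methylbut-2-en-1-yl)-3-(2,4,5-trimethoxyphenyl)-5,6-dihydro-4H-chromen-4-one, via enaminone 9 (not isolated)
Conditions: Me2NCH(OMe)2 (2.5 equiv), toluene, 90 °C, slow N2 stream, 4 h
Reagents that add atoms: N,N-dimethylformamide dimethyl acetal (COC(OC)N(C)C)
Why: Aminomethylenation of the only CH2 flanked by a ketone and an aryl group gives enaminone 9, and 6-endo addition–elimination by the enol oxygen at C1 with loss of dimethylamine should close ring C as a 4-pyranone (the amide-acetal isoflavone closure applied to a cyclic β-diketone); the C6 stereocentre disappears as C4a becomes sp2.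

Step 6
Reactants: 10 7-methoxy-8-(3-methylbut-2-en-1-yl)-3-(2,4,5-trimethoxyphenyl)-5,6-dihydro-4H-chromen-4-one
Product: 11 prebarbigerone (7-methoxy-8-(3-methylbut-2-en-1-yl)-3-(2,4,5-trimethoxyphenyl)-4H-chromen-4-one)
Conditions: DDQ (1.1 equiv), 1,4-dioxane, rt, 1–2 h; filter, aq. NaHCO3 wash
Reagents that add atoms: none
Why: Dehydrogenative aromatisation with DDQ: hydride abstraction from C5 gives an arenium ion stabilised by O1 and the 7-OMe group, and loss of the C6 proton gives ring A; this should outrun hydride abstraction at the prenyl CH2, and no free phenol is present that could cyclise oxidatively onto the prenyl group.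

## Compound list

1 | cyclohexane-1,3-dione | O=C1CCCC(=O)C1 | starting material
2 | 1-bromo-3-methylbut-2-ene (prenyl bromide) | CC(C)=CCBr | starting material
3 | 2-(3-methylbut-2-en-1-yl)cyclohexane-1,3-dione (enolised in solution) | CC(C)=CCC1C(=O)CCCC1=O | intermediate
4 | 3-methoxy-2-(3-methylbut-2-en-1-yl)cyclohex-2-en-1-one | COC1=C(CC=C(C)C)C(=O)CCC1 | intermediate
5 | (2,4,5-trimethoxyphenyl)acetic acid | COc1cc(OC)c(CC(=O)O)cc1OC | starting material
6 | 1-(1H-benzotriazol-1-yl)-2-(2,4,5-trimethoxyphenyl)ethan-1-one | COc1cc(OC)c(CC(=O)n2nnc3ccccc32)cc1OC | intermediate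
7 | lithium 5-methoxy-6-(3-methylbut-2-en-1-yl)cyclohexa-1,5-dien-1-olate (kinetic dienolate of 4, not isolated) | [Li+].[O-]C1=CCCC(OC)=C1CC=C(C)C | intermediate
8 | 3-methoxy-2-(3-methylbut-2-en-1-yl)-6-[(2,4,5-trimethoxyphenyl)acetyl]cyclohex-2-en-1-one (racemic keto form, largely enolised) | COC1=C(CC=C(C)C)C(=O)C(CC1)C(=O)Cc1cc(OC)c(OC)cc1OC | intermediate
9 | 6-[3-(dimethylamino)-2-(2,4,5-trimethoxyphenyl)prop-2-enoyl]-3-methoxy-2-(3-methylbut-2-en-1-yl)cyclohex-2-en-1-one (racemic, alkene geometry not defined, not isolated) | COC1=C(CC=C(C)C)C(=O)C(CC1)C(=O)C(=CN(C)C)c1cc(OC)c(OC)cc1OC | intermediate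
10 | 7-methoxy-8-(3-methylbut-2-en-1-yl)-3-(2,4,5-trimethoxyphenyl)-5,6-dihydro-4H-chromen-4-one (achiral) | COC1=C(CC=C(C)C)C2=C(CC1)C(=O)C(=CO2)c1cc(OC)c(OC)cc1OC | intermediate
11 | prebarbigerone, 7-methoxy-8-(3-methylbut-2-en-1-yl)-3-(2,4,5-trimethoxyphenyl)-4H-chromen-4-one (achiral) | COc1cc(OC)c(-c2coc3c(CC=C(C)C)c(OC)ccc3c2=O)cc1OC | target

Total step count: 6. Longest linear sequence: 5 steps (steps 1, 2, 4, 5 and 6 from cyclohexane-1,3-dione); step 3 is a one-step side branch.

Steps most likely to fail, with fallbacks: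

1. Step 4 (C-acylation). Proton transfer from the acidic benzylic CH2 of the acyl donor to the dienolate, or O-acylation of the dienolate, could divert the reaction. The fallback sets out from acid 5 and dienolate 7 and comes back at diketone 8.
   - Reduction of 5 with BH3·THF would give 2-(2,4,5-trimethoxyphenyl)ethan-1-ol F1.
   - Dess–Martin oxidation would give (2,4,5-trimethoxyphenyl)acetaldehyde F2, to be used at once.
   - Aldol addition of 7 to F2 at −78 °C would give 6-[1-hydroxy-2-(2,4,5-trimethoxyphenyl)ethyl]-3-methoxy-2-(3-methylbut-2-en-1-yl)cyclohex-2-en-1-one F3 as a mixture of racemic diastereomers.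
   - Dess–Martin oxidation of F3 would give 8.
   - An aldehyde is a far better electrophile than an acyl donor, so addition should outrun proton transfer and O-attack is not productive.

2. Step 6 (aromatisation). Hydride abstraction could compete at the doubly allylic CH2 of the prenyl group, or the product could be oxidised further at the same position. The fallback sets out from diketone 8 and comes back at target 11; it uses no hydride-abstracting oxidant.
   - Selenenylation of 8 at C6 with PhSeCl and pyridine (CH2Cl2, 0 °C) would give 3-methoxy-2-(3-methylbut-2-en-1-yl)-6-(phenylselanyl)-6-[(2,4,5-trimethoxyphenyl)acetyl]cyclohex-2-en-1-one F4.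
   - H2O2 at 0 °C would give the selenoxide 3-methoxy-2-(3-methylbut-2-en-1-yl)-6-(phenylseleninyl)-6-[(2,4,5-trimethoxyphenyl)acetyl]cyclohex-2-en-1-one F5.
   - Syn-elimination of F5 towards C5 and enolisation should give 1-[2-hydroxy-4-methoxy-3-(3-methylbut-2-en-1-yl)phenyl]-2-(2,4,5-trimethoxyphenyl)ethan-1-one F6.
   - Ring C would then be closed with Me2NCH(OMe)2 in toluene at 90 °C through 3-(dimethylamino)-1-[2-hydroxy-4-methoxy-3-(3-methylbut-2-en-1-yl)phenyl]-2-(2,4,5-trimethoxyphenyl)prop-2-en-1-one F7 to give 11.

3. Step 5 (ring C closure). The amide acetal could O-methylate the enolised diketone, or the liberated dimethylamine could exchange the vinylogous 7-OMe group. The fallback sets out from diketone 8 and comes back at dihydrochromone 10; it avoids both the methylating acetal and the free amine.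
   - Claisen C-formylation of the twice-deprotonated diketone at its benzylic CH2 with LiN(i-Pr)2 (2.2 equiv) and ethyl formate (THF, −78 → 0 °C) would give 6-[3-hydroxy-2-(2,4,5-trimethoxyphenyl)prop-2-enoyl]-3-methoxy-2-(3-methylbut-2-en-1-yl)cyclohex-2-en-1-one F8.
   - Cyclodehydration of F8 with catalytic pyridinium p-toluenesulfonate in toluene (the classical 1,3,5-tricarbonyl route to 4-pyranones) would give 10.

Further compounds

F1 | step 4 | 2-(2,4,5-trimethoxyphenyl)ethan-1-ol | COc1cc(OC)c(CCO)cc1OC
F2 | step 4 | (2,4,5-trimethoxyphenyl)acetaldehyde | COc1cc(OC)c(CC=O)cc1OC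
F3 | step 4 | 6-[1-hydroxy-2-(2,4,5-trimethoxyphenyl)ethyl]-3-methoxy-2-(3-methylbut-2-en-1-yl)cyclohex-2-en-1-one (mixture of racemic diastereomers) | COC1=C(CC=C(C)C)C(=O)C(CC1)C(O)Cc1cc(OC)c(OC)cc1OC
F4 | step 6 | 3-methoxy-2-(3-methylbut-2-en-1-yl)-6-(phenylselanyl)-6-[(2,4,5-trimethoxyphenyl)acetyl]cyclohex-2-en-1-one (racemic) | COC1=C(CC=C(C)C)C(=O)C(CC1)([Se]c1ccccc1)C(=O)Cc1cc(OC)c(OC)cc1OC
F5 | step 6 | 3-methoxy-2-(3-methylbut-2-en-1-yl)-6-(phenylseleninyl)-6-[(2,4,5-trimethoxyphenyl)acetyl]cyclohex-2-en-1-one (selenoxide, mixture of stereoisomers) | COC1=C(CC=C(C)C)C(=O)C(CC1)([Se](=O)c1ccccc1)C(=O)Cc1cc(OC)c(OC)cc1OC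
F6 | step 6 | 1-[2-hydroxy-4-methoxy-3-(3-methylbut-2-en-1-yl)phenyl]-2-(2,4,5-trimethoxyphenyl)ethan-1-one | COc1ccc(C(=O)Cc2cc(OC)c(OC)cc2OC)c(O)c1CC=C(C)C
F7 | step 6 | 3-(dimethylamino)-1-[2-hydroxy-4-methoxy-3-(3-methylbut-2-en-1-yl)phenyl]-2-(2,4,5-trimethoxyphenyl)prop-2-en-1-one (alkene geometry not defined) | COc1ccc(C(=O)C(=CN(C)C)c2cc(OC)c(OC)cc2OC)c(O)c1CC=C(C)C
F8 | step 5 | 6-[3-hydroxy-2-(2,4,5-trimethoxyphenyl)prop-2-enoyl]-3-methoxy-2-(3-methylbut-2-en-1-yl)cyclohex-2-en-1-one (racemic, enol geometry not defined) | COC1=C(CC=C(C)C)C(=O)C(CC1)C(=O)C(=CO)c1cc(OC)c(OC)cc1OC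
A1 | direct plan | 1-[4-(benzyloxy)-2-hydroxyphenyl]ethan-1-one (4-O-benzylresacetophenone) | CC(=O)c1ccc(OCc2ccccc2)cc1O
A2 | direct plan | 2,4,5-trimethoxybenzaldehyde | COc1cc(OC)c(C=O)cc1OC
A3 | direct plan | (E)-1-[4-(benzyloxy)-2-hydroxyphenyl]-3-(2,4,5-trimethoxyphenyl)prop-2-en-1-one | COc1cc(OC)c(/C=C/C(=O)c2ccc(OCc3ccccc3)cc2O)cc1OC
A4 | direct plan | 7-(benzyloxy)-3-(2,4,5-trimethoxyphenyl)-4H-chromen-4-one | COc1cc(OC)c(-c2coc3cc(OCc4ccccc4)ccc3c2=O)cc1OC
A5 | direct plan | 7-[(2-methylbut-3-en-2-yl)oxy]-3-(2,4,5-trimethoxyphenyl)-4H-chromen-4-one | COc1cc(OC)c(-c2coc3cc(OC(C)(C)C=C)ccc3c2=O)cc1OC
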